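**Retrosynthetic overview**
- Structural feature: four adjacent carbons of the benzene ring, C3' to C6', carry Br, H, Br, H, the same pattern as C3 to C6 of 3,5-dibromo-2-pyrone. The other two, C2' (OH) and C1' (pyrrol-2-yl), match the carboxyl and α-carbons of a pyrrol-2-ylacetic acid.
- Last disconnections: the three pyrrole C–Br bonds (C3, C4, C5) and the N–H, leading back to 2,4-dibromo-6-(1-tosylpyrrol-2-yl)phenol.
- Key disconnection: C2'–C3' and C1'–C6' of the benzene ring, leading back to 3,5-dibromo-2-pyrone and the bis(trimethylsilyl) ketene acetal of (1-tosylpyrrol-2-yl)acetic acid, joined by (4+2) addition followed by loss of CO2 and Me3SiOH.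
- Building blocks: the pyrone comes from coumalic acid by bromodecarboxylation. The ketene acetal comes from pyrrole and ethyl diazoacetate by carbene transfer, N-tosylation, saponification and double silylation.
- Ring order: the pyrrole ring is bought, and the benzene ring is the only ring formed.

Key step: step 6

Remark: the target is achiral. The stereocentres of the two transient sp3-containing intermediates of the key step form racemic and unassigned and are erased on aromatisation, so their SMILES carry no descriptors.

**Step 1**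
Reactants: 1 coumalic acid (2-oxo-2H-pyran-5-carboxylic acid)
Product: 3 3,5-dibromo-2H-pyran-2-one, via 5-bromo-2H-pyran-2-one 2 (not isolated)
Conditions: NBS (2.5 equiv), Bu4NBr (cat.), CHCl3, 50 °C
Reagents that add atoms: N-bromosuccinimide, O=C1CCC(=O)N1Br
Why: Hunsdiecker-type bromodecarboxylation at C5, followed by electrophilic bromination (addition–elimination) at C3 next to the lactone carbonyl, is the established one-flask entry to this pyrone.

**Step 2**
Reactants: 4 pyrrole; 5 ethyl diazoacetate
Product: 6 ethyl 2-(1H-pyrrol-2-yl)acetate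
Conditions: Cu(acac)2 (2 mol %), neat pyrrole (5 equiv), slow addition of 5, 80 °C
Reagents that add atoms: none
Why: Copper-catalysed carbene transfer from a diazoacetate to N–H pyrrole is a classical formal C–H insertion that goes to the α-position, and the excess of pyrrole suppresses double alkylation.

**Step 3**
Reactants: 6 ethyl 2-(1H-pyrrol-2-yl)acetate
Product: 7 ethyl 2-(1-tosyl-1H-pyrrol-2-yl)acetate
Conditions: NaH (1.05 equiv), THF, 0 °C; cannulated into TsCl (1.2 equiv), THF, 0 °C → rt
Reagents that add atoms: p-toluenesulfonyl chloride, Cc1ccc(cc1)S(=O)(=O)Cl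
Why: N-sulfonylation of a pyrrole after N–H deprotonation is standard, and inverse addition into excess TsCl traps the nitrogen anion before proton exchange with the ester α-CH2 can matter.

**Step 4**
Reactants: 7 ethyl 2-(1-tosyl-1H-pyrrol-2-yl)acetate
Product: 8 2-(1-tosyl-1H-pyrrol-2-yl)acetic acid
Conditions: LiOH·H2O (2 equiv), THF/H2O 3:1, 0 °C → rt; then 1 M HCl to pH 3
Reagents that add atoms: lithium hydroxide, [Li+].[OH-]
Why: Saponification at or below room temperature is much faster than hydroxide attack at the sulfur of a non-acylated N-tosylpyrrole, and the sulfonyl group also guards the pyrrolylacetic acid against acid-induced decarboxylation on work-up.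

**Step 5**
Reactants: 8 2-(1-tosyl-1H-pyrrol-2-yl)acetic acid
Product: 10 2-[2,2-bis(trimethylsilyloxy)ethenyl]-1-tosyl-1H-pyrrole, via silyl ester 9 (not isolated)
Conditions: LiHMDS (1.05 equiv), THF, −78 °C, then TMSCl (1.1 equiv), → 0 °C; recooled to −78 °C, LiHMDS (1.1 equiv), then TMSCl (1.3 equiv), → rt; pentane, filtration under Ar, no aqueous work-up
Reagents that add atoms: chlorotrimethylsilane, C[Si](C)(C)Cl
Why: This is the standard bis(silyl) ketene acetal preparation by O-silylation, α-deprotonation and a second O-silylation; the arylacetate-type CH2 of 9 is acidic enough for LiHMDS, a base too weak to metalate C5 of the sulfonylpyrrole or the tolyl group.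

**Step 6**
Reactants: 3 3,5-dibromo-2H-pyran-2-one; 10 2-[2,2-bis(trimethylsilyloxy)ethenyl]-1-tosyl-1H-pyrrole
Product: 14 2,4-dibromo-6-(1-tosyl-1H-pyrrol-2-yl)phenol, via bridged lactone 11 (not isolated), via cyclohexadiene 12 (not isolated), via aryl silyl ether 13 (not isolated)
Conditions: 10 (1.5 equiv), xylenes, sealed tube, Ar, 90 °C until 3 is consumed, then 140 °C; then 1 M HCl, THF, rt
Reagents that add atoms: none
Why: In this inverse-electron-demand Diels–Alder reaction the electron-rich C=C of 10 adds across C3 and C6 of the electron-poor pyrone diene of 3, an intermolecular, concerted but asynchronous (4+2) closure that makes C1'–C6' and C2'–C3' and gives bridged lactone 11. On further heating 11 expels CO2 by retro-(4+2) to give cyclohexadiene 12, whose gem-bis(silyloxy) carbon ionises next to an allylic, pyrrolyl-activated C–H so that 1,2-loss of Me3SiOH aromatises the new six-membered ring to 13, and dilute acid then removes the last silyl group. The closest known reaction type is the benzannulation of 2-pyrones with ketene acetals and enol ethers (cycloaddition, decarboxylation, loss of ROH), and 3,5-dibromo-2-pyrone is an established diene for silyl enol ethers. Regiocontrol is the one selectivity required: the largest HOMO coefficient of 10 sits on the CH carbon carrying the pyrrole and the largest LUMO coefficient of 3 on the unsubstituted C6 (the δ-position of the dienoate), so these two carbons bond first and the acetal carbon closes onto C3 beside bromine, while N-sulfonylation lowers the nucleophilicity of the pyrrole carbons enough that the acetal alone dictates this polarity. The stereocentres of 11 and 12 (endo/exo mixture accepted) all vanish on aromatisation, so no stereocontrol is called for. Both acetal oxygens carry the same silyl group so either may leave with the same outcome, no sp3 C–H lies next to a C–Br so HBr cannot be lost, and holding the lower temperature until 3 is consumed keeps the silanol released later from protonating unreacted 10.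

**Step 7**
Reactants: 14 2,4-dibromo-6-(1-tosyl-1H-pyrrol-2-yl)phenol
Product: 15 2,4-dibromo-6-(1H-pyrrol-2-yl)phenol
Conditions: 5 M aq NaOH, 1,4-dioxane, 90 °C; then 1 M HCl to pH 5–6
Reagents that add atoms: none
Why: Hydroxide cleaves the N–S bond of an N-sulfonylpyrrole by nucleophilic attack at sulfur (and would equally remove the group after any migration to the neighbouring phenoxide oxygen), the alcohol-free medium avoids an alkyl tosylate that could alkylate the phenoxide, and the bromines on the phenoxide ring are inert to SNAr.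

**Step 8**
Reactants: 15 2,4-dibromo-6-(1H-pyrrol-2-yl)phenol
Product: 18 pentabromopseudilin [2,4-dibromo-6-(3,4,5-tribromo-1H-pyrrol-2-yl)phenol], via 5-bromopyrrole 16 (not isolated), via 3,5-dibromopyrrole 17 (not isolated)
Conditions: NBS (3.0 equiv), THF, −78 → 0 °C, dark; aq Na2S2O3
Reagents that add atoms: N-bromosuccinimide, O=C1CCC(=O)N1Br
Why: In this electrophilic aromatic substitution the free N–H pyrrole is by far the most electron-rich ring and should take up bromine at C5, C3 and C4 in turn, whereas both ortho positions and the para position of the phenol are already occupied, so three equivalents at low temperature should stop at the pentabromide.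

**Compound list**
1 | coumalic acid | O=C(O)c1ccc(=O)oc1 | starting material
2 | 5-bromo-2H-pyran-2-one | O=c1ccc(Br)co1 | intermediate
3 | 3,5-dibromo-2H-pyran-2-one | O=c1occ(Br)cc1Br | intermediate
4 | pyrrole | c1cc[nH]c1 | starting material
5 | ethyl diazoacetate | CCOC(=O)C=[N+]=[N-] | starting material
6 | ethyl 2-(1H-pyrrol-2-yl)acetate | CCOC(=O)Cc1ccc[nH]1 | intermediate
7 | ethyl 2-(1-tosyl-1H-pyrrol-2-yl)acetate | CCOC(=O)Cc1cccn1S(=O)(=O)c1ccc(C)cc1 | intermediate
8 | 2-(1-tosyl-1H-pyrrol-2-yl)acetic acid | OC(=O)Cc1cccn1S(=O)(=O)c1ccc(C)cc1 | intermediate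
9 | trimethylsilyl 2-(1-tosyl-1H-pyrrol-2-yl)acetate | C[Si](C)(C)OC(=O)Cc1cccn1S(=O)(=O)c1ccc(C)cc1 | intermediate
10 | 2-[2,2-bis(trimethylsilyloxy)ethenyl]-1-tosyl-1H-pyrrole | C[Si](C)(C)OC(O[Si](C)(C)C)=Cc1cccn1S(=O)(=O)c1ccc(C)cc1 | intermediate
11 | 4,6-dibromo-8,8-bis(trimethylsilyloxy)-7-(1-tosyl-1H-pyrrol-2-yl)-2-oxabicyclo[2.2.2]oct-5-en-3-one (racemic, endo/exo unassigned) | O=C1OC2C(Br)=CC1(Br)C(O[Si](C)(C)C)(O[Si](C)(C)C)C2c1cccn1S(=O)(=O)c1ccc(C)cc1 | intermediate
12 | 2-[3,5-dibromo-6,6-bis(trimethylsilyloxy)cyclohexa-2,4-dien-1-yl]-1-tosyl-1H-pyrrole (racemic) | BrC1=CC(Br)=CC(c2cccn2S(=O)(=O)c2ccc(C)cc2)C1(O[Si](C)(C)C)O[Si](C)(C)C | intermediate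
13 | 2-[3,5-dibromo-2-(trimethylsilyloxy)phenyl]-1-tosyl-1H-pyrrole | C[Si](C)(C)Oc1c(Br)cc(Br)cc1-c1cccn1S(=O)(=O)c1ccc(C)cc1 | intermediate
14 | 2,4-dibromo-6-(1-tosyl-1H-pyrrol-2-yl)phenol | Oc1c(Br)cc(Br)cc1-c1cccn1S(=O)(=O)c1ccc(C)cc1 | intermediate
15 | 2,4-dibromo-6-(1H-pyrrol-2-yl)phenol | Oc1c(Br)cc(Br)cc1-c1ccc[nH]1 | intermediate
16 | 2,4-dibromo-6-(5-bromo-1H-pyrrol-2-yl)phenol | Oc1c(Br)cc(Br)cc1-c1ccc(Br)[nH]1 | intermediate
17 | 2,4-dibromo-6-(3,5-dibromo-1H-pyrrol-2-yl)phenol | Oc1c(Br)cc(Br)cc1-c1[nH]c(Br)cc1Br | intermediate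
18 | pentabromopseudilin | Oc1c(Br)cc(Br)cc1-c1[nH]c(Br)c(Br)c1Br | target

**Step count**
- Total step count: 8.
- Longest linear sequence: 7 steps, from pyrrole 4 through 6, 7, 8, 10, 14 and 15 to 18. Step 1 is a one-step side branch.

**Steps most likely to fail**

1. **Step 6.**
   - What may go wrong:
     - The ring closure may be slow, because the second bond forms between the bromine-bearing C3 and a fully substituted acetal carbon.
     - Conjugate addition at C6 with silyl transfer may take the place of cycloaddition.
     - The ketene acetal may be protodesilylated by adventitious moisture or by released silanol.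
   - Fallback: the aryl–pyrrole bond is made by cross-coupling in place of benzannulation. It sets out from pyrrole 4.
     - Boc2O and DMAP in MeCN give tert-butyl 1H-pyrrole-1-carboxylate F1.
     - LDA in THF at −78 °C, then B(OMe)3 and dilute acid, give [1-(tert-butoxycarbonyl)-1H-pyrrol-2-yl]boronic acid F2.
     - Commercial 2,4-dibromophenol is iodinated at its free ortho position with NIS in MeCN to 2,4-dibromo-6-iodophenol F3.
     - Suzuki–Miyaura coupling of F2 and F3 uses Pd(PPh3)4, Na2CO3, DME/H2O at 60 °C. It is chemoselective for the carbon–iodine bond over the carbon–bromine bonds and gives tert-butyl 2-(3,5-dibromo-2-hydroxyphenyl)-1H-pyrrole-1-carboxylate F4.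
     - NaOMe in MeOH/THF at rt removes the carbamate, and the route is rejoined at 15.

2. **Step 5.**
   - What may go wrong:
     - The very labile bis(trimethylsilyl) acetal may hydrolyse during isolation.
     - The second deprotonation may be incomplete.
     - Some silylation may occur at carbon.
   - Fallback: a sturdier mixed alkyl silyl ketene acetal is made directly from the ester, which also skips step 4. It sets out from 7.
     - LiHMDS in THF/DMPU at −78 °C, then TBSCl, give the ethyl tert-butyldimethylsilyl ketene acetal F5 (E/Z mixture, immaterial). This acetal tolerates a brief aqueous wash.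
     - Heated with pyrone 3 as in step 6, F5 should pass through the bridged lactone F6 and the cyclohexadiene F7.
     - Loss of ethanol, the more basic and therefore more readily acid-activated leaving group of the mixed acetal, gives the aryl tert-butyldimethylsilyl ether F8.
     - TBAF in THF then rejoins the route at 14.

3. **Step 8.**
   - What may go wrong:
     - The electron-rich N–H pyrrole may be oxidised or may oligomerise under acid.
     - Electrophilic bromine may attack the free phenol ring at an ipso position, with dearomatisation.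
   - Fallback: the phenol is masked before bromination. It sets out from 15.
     - Ac2O in pyridine at 0 °C acylates only the phenol oxygen, giving 2,4-dibromo-6-(1H-pyrrol-2-yl)phenyl acetate F9.
     - Pyridinium tribromide (3 equiv) in CH2Cl2 at 0 °C fills the three pyrrole positions, giving 2,4-dibromo-6-(3,4,5-tribromo-1H-pyrrol-2-yl)phenyl acetate F10.
     - K2CO3 in MeOH at rt cleaves the acetate, and the route is rejoined at 18.

**Further compounds**
F1 | step 6 | tert-butyl 1H-pyrrole-1-carboxylate | CC(C)(C)OC(=O)n1cccc1
F2 | step 6 | [1-(tert-butoxycarbonyl)-1H-pyrrol-2-yl]boronic acid | CC(C)(C)OC(=O)n1cccc1B(O)O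
F3 | step 6 | 2,4-dibromo-6-iodophenol | Oc1c(Br)cc(Br)cc1I
F4 | step 6 | tert-butyl 2-(3,5-dibromo-2-hydroxyphenyl)-1H-pyrrole-1-carboxylate | CC(C)(C)OC(=O)n1cccc1-c1cc(Br)cc(Br)c1O
F5 | step 5 | 2-[2-ethoxy-2-(tert-butyldimethylsilyloxy)ethenyl]-1-tosyl-1H-pyrrole (E/Z mixture) | CCOC(O[Si](C)(C)C(C)(C)C)=Cc1cccn1S(=O)(=O)c1ccc(C)cc1
F6 | step 5 | 4,6-dibromo-8-ethoxy-8-(tert-butyldimethylsilyloxy)-7-(1-tosyl-1H-pyrrol-2-yl)-2-oxabicyclo[2.2.2]oct-5-en-3-one (racemic, unassigned) | O=C1OC2C(Br)=CC1(Br)C(OCC)(O[Si](C)(C)C(C)(C)C)C2c1cccn1S(=O)(=O)c1ccc(C)cc1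
F7 | step 5 | 2-[3,5-dibromo-6-ethoxy-6-(tert-butyldimethylsilyloxy)cyclohexa-2,4-dien-1-yl]-1-tosyl-1H-pyrrole (racemic, unassigned) | BrC1=CC(Br)=CC(c2cccn2S(=O)(=O)c2ccc(C)cc2)C1(OCC)O[Si](C)(C)C(C)(C)C
F8 | step 5 | 2-[3,5-dibromo-2-(tert-butyldimethylsilyloxy)phenyl]-1-tosyl-1H-pyrrole | CC(C)(C)[Si](C)(C)Oc1c(Br)cc(Br)cc1-c1cccn1S(=O)(=O)c1ccc(C)cc1
F9 | step 8 | 2,4-dibromo-6-(1H-pyrrol-2-yl)phenyl acetate | CC(=O)Oc1c(Br)cc(Br)cc1-c1ccc[nH]1
F10 | step 8 | 2,4-dibromo-6-(3,4,5-tribromo-1H-pyrrol-2-yl)phenyl acetate | CC(=O)Oc1c(Br)cc(Br)cc1-c1[nH]c(Br)c(Br)c1Br
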